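**Strategy.** The route rests on disconnecting the furan O1–C2 bond. In the target, O1–C2 of the furan ring (an aryl enol ether) sits next to a C3 aroyl group whose ring carries a 2-hydroxyl: together these are what is left of a flavone pyranone after its ring oxygen has been displaced from C2 by a phenol on a C3 aryl group. The key step therefore converts a 3-arylflavone, whose C3 substituent is the phloretin A ring with only the hydroxyl between the biaryl bond and the propanoyl group free, into the 3-aroyl-2-arylbenzofuran in one base-mediated operation that closes the furan and opens the pyranone. All other hydroxyls are benzyl ethers.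

Key step: step 8

Assumption: the target has no stereogenic element, so it is made as the achiral compound drawn and no enantioselective step is needed.

Remark on the design: the spectator hydroxyls are carried as benzyl ethers and O2' as a MOM ether, so the precursor is unmasked by dilute acid and the target is released by neutral hydrogenolysis. Primed locants (C2', C3', O4' and so on) refer to the phloretin A ring.

**Route**

Step 1
Reactants: 1 1-[4-(benzyloxy)-2-hydroxyphenyl]ethan-1-one; 2 4-(benzyloxy)benzaldehyde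
Product: 3 (E)-1-[4-(benzyloxy)-2-hydroxyphenyl]-3-[4-(benzyloxy)phenyl]prop-2-en-1-one
Conditions: KOH (50% aq.), EtOH, rt; then dil. HCl
Reagents that add atoms: none
Why: Claisen–Schmidt condensation of the acetophenone enolate with a non-enolisable aldehyde, followed by E1cB dehydration, should give the thermodynamically preferred E-enone, as is routine for 2'-hydroxychalcones.

Step 2
Reactants: 3 (E)-1-[4-(benzyloxy)-2-hydroxyphenyl]-3-[4-(benzyloxy)phenyl]prop-2-en-1-one
Product: 4 7-(benzyloxy)-2-[4-(benzyloxy)phenyl]-4H-chromen-4-one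
Conditions: I2 (10 mol %), DMSO, 130 °C; aq. Na2S2O3 work-up
Reagents that add atoms: none
Why: Iodine-catalysed oxidative cyclisation of a 2'-hydroxychalcone in DMSO (6-endo oxa-Michael addition, then iodination and loss of HI, with DMSO reoxidising the iodide) is a standard flavone synthesis that benzyl aryl ethers at these positions should survive.

Step 3
Reactants: 5 phloretin
Product: 6 1-[2,4-bis(benzyloxy)-6-hydroxyphenyl]-3-[4-(benzyloxy)phenyl]propan-1-one
Conditions: BnBr (3.1 equiv), K2CO3, DMF, rt → 50 °C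
Reagents that add atoms: benzyl bromide, BrCc1ccccc1
Why: Williamson etherification should stop at the tri-ether because the remaining ortho hydroxyl is hydrogen-bonded to the ketone and is the least nucleophilic, the usual behaviour of 2-acylphloroglucinols.

Step 4
Reactants: 6 1-[2,4-bis(benzyloxy)-6-hydroxyphenyl]-3-[4-(benzyloxy)phenyl]propan-1-one
Product: 7 1-[4,6-bis(benzyloxy)-2-hydroxy-3-iodophenyl]-3-[4-(benzyloxy)phenyl]propan-1-one
Conditions: BnMe3N+ ICl2− (1.05 equiv), NaHCO3, CH2Cl2/MeOH, rt
Reagents that add atoms: benzyltrimethylammonium dichloroiodate, C[N+](C)(C)Cc1ccccc1.Cl[I-]Cl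
Why: Electrophilic aromatic iodination should occur on the trioxygenated ring rather than the B ring and, as is established for 2-hydroxy-4,6-dialkoxyaryl ketones, at C3' next to the chelated hydroxyl (para to O6') rather than at C5' between two ether groups.

Step 5
Reactants: 7 1-[4,6-bis(benzyloxy)-2-hydroxy-3-iodophenyl]-3-[4-(benzyloxy)phenyl]propan-1-one
Product: 8 1-[4,6-bis(benzyloxy)-3-iodo-2-(methoxymethoxy)phenyl]-3-[4-(benzyloxy)phenyl]propan-1-one
Conditions: NaH (1.1 equiv), DMF, 0 °C; MOMCl, 0 °C → rt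
Reagents that add atoms: chloromethyl methyl ether, COCCl
Why: O-alkylation of the sodium phenoxide with the small, reactive chloromethyl ether (Williamson-type acetal formation) masks the only acidic hydroxyl before the organozinc coupling and is later removable by acid without touching benzyl ethers.

Step 6
Reactants: 4 7-(benzyloxy)-2-[4-(benzyloxy)phenyl]-4H-chromen-4-one; 8 1-[4,6-bis(benzyloxy)-3-iodo-2-(methoxymethoxy)phenyl]-3-[4-(benzyloxy)phenyl]propan-1-one
Product: 11 7-(benzyloxy)-2-[4-(benzyloxy)phenyl]-3-{4,6-bis(benzyloxy)-3-[3-(4-(benzyloxy)phenyl)propanoyl]-2-(methoxymethoxy)phenyl}-4H-chromen-4-one, via 3-lithioflavone 9 (not isolated), via flavon-3-ylzinc chloride 10 (not isolated)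
Conditions: 4 (1.3 equiv), LDA, THF, −78 °C; ZnCl2, −78 °C → rt; then 8, Pd2(dba)3 (2.5 mol %), SPhos (10 mol %), THF, 60 °C
Reagents that add atoms: none
Why: Deprotonation of flavones at C3 by LDA at −78 °C is known, transmetalation to zinc before warming gives a stable nucleophile that tolerates the enolisable ketone of 8, and Negishi cross-coupling with a bulky dialkylbiarylphosphine ligand is an established way to form such a hindered sp2–sp2 bond.

Step 7
Reactants: 11 7-(benzyloxy)-2-[4-(benzyloxy)phenyl]-3-{4,6-bis(benzyloxy)-3-[3-(4-(benzyloxy)phenyl)propanoyl]-2-(methoxymethoxy)phenyl}-4H-chromen-4-one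
Product: 12 7-(benzyloxy)-2-[4-(benzyloxy)phenyl]-3-{4,6-bis(benzyloxy)-3-[3-(4-(benzyloxy)phenyl)propanoyl]-2-hydroxyphenyl}-4H-chromen-4-one
Conditions: 3 M HCl (aq.), MeOH/THF, 50 °C
Reagents that add atoms: none
Why: Acid-catalysed cleavage of the MOM acetal (transacetalisation to methanol) should free O2' while benzyl ethers and the chromone are inert to dilute acid.

Step 8
Reactants: 12 7-(benzyloxy)-2-[4-(benzyloxy)phenyl]-3-{4,6-bis(benzyloxy)-3-[3-(4-(benzyloxy)phenyl)propanoyl]-2-hydroxyphenyl}-4H-chromen-4-one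
Product: 14 1-{4,6-bis(benzyloxy)-3-[4-(benzyloxy)-2-hydroxybenzoyl]-2-[4-(benzyloxy)phenyl]-1-benzofuran-7-yl}-3-[4-(benzyloxy)phenyl]propan-1-one, via ketal enolate 13 (not isolated)
Conditions: DBU (0.2 equiv), DMF, 60 °C; AcOH quench
Reagents that add atoms: none
Why: Proposed new method: DBU generates the O2' phenoxide of 12, which adds to C2 of the chromone (oxa-Michael addition to the vinylogous ester) to give the ketal enolate 13, and this expels the pyranone oxygen as an o-acylphenoxide (E1cB), so that the furan O1–C2 bond forms as the pyranone opens and proton transfer to the released phenoxide regenerates the base. The closest known reaction types are the ring opening and recyclisation of chromones by external nucleophiles attacking C2 and the oxa-Michael/retro-oxa-Michael interconversion of 2'-hydroxychalcones and flavanones. The one new ring, the furan, closes in the 5-endo-trig mode, which is formally disfavoured but should be reachable because the twisted biaryl axis holds O2' over the π face at C2 and because the addition need only be reversible, the elimination being the irreversible exit. No stereocentre is created, since the ketal carbon of 13 becomes sp2 again in 14. The step needs chemoselectivity between the two oxygens flanking the biaryl bond, which is secured by O4' being a benzyl ether so that O2' is the only free hydroxyl in 12, and its direction is secured by the gain of benzofuran aromaticity and a chelated 2-hydroxyaryl ketone.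

Step 9
Reactants: 14 1-{4,6-bis(benzyloxy)-3-[4-(benzyloxy)-2-hydroxybenzoyl]-2-[4-(benzyloxy)phenyl]-1-benzofuran-7-yl}-3-[4-(benzyloxy)phenyl]propan-1-one
Product: 15 1-[3-(2,4-dihydroxybenzoyl)-4,6-dihydroxy-2-(4-hydroxyphenyl)-1-benzofuran-7-yl]-3-(4-hydroxyphenyl)propan-1-one
Conditions: H2 (1 atm), 10% Pd/C, EtOAc/MeOH, rt
Reagents that add atoms: none
Why: Palladium-catalysed hydrogenolysis should remove all five benzyl aryl ethers under neutral conditions, while the two chelated, electron-rich aryl ketones and the aromatic, fully substituted furan double bond should resist reduction at 1 atm and room temperature.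

**Compound list**

1 | 1-[4-(benzyloxy)-2-hydroxyphenyl]ethan-1-one | CC(=O)c1ccc(OCc2ccccc2)cc1O | starting material
2 | 4-(benzyloxy)benzaldehyde | O=Cc1ccc(OCc2ccccc2)cc1 | starting material
3 | (E)-1-[4-(benzyloxy)-2-hydroxyphenyl]-3-[4-(benzyloxy)phenyl]prop-2-en-1-one | O=C(/C=C/c1ccc(OCc2ccccc2)cc1)c1ccc(OCc2ccccc2)cc1O | intermediate
4 | 7-(benzyloxy)-2-[4-(benzyloxy)phenyl]-4H-chromen-4-one | O=c1cc(-c2ccc(OCc3ccccc3)cc2)oc2cc(OCc3ccccc3)ccc12 | intermediate
5 | phloretin, 3-(4-hydroxyphenyl)-1-(2,4,6-trihydroxyphenyl)propan-1-one | O=C(CCc1ccc(O)cc1)c1c(O)cc(O)cc1O | starting material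
6 | 1-[2,4-bis(benzyloxy)-6-hydroxyphenyl]-3-[4-(benzyloxy)phenyl]propan-1-one | O=C(CCc1ccc(OCc2ccccc2)cc1)c1c(O)cc(OCc2ccccc2)cc1OCc1ccccc1 | intermediate
7 | 1-[4,6-bis(benzyloxy)-2-hydroxy-3-iodophenyl]-3-[4-(benzyloxy)phenyl]propan-1-one | O=C(CCc1ccc(OCc2ccccc2)cc1)c1c(O)c(I)c(OCc2ccccc2)cc1OCc1ccccc1 | intermediate
8 | 1-[4,6-bis(benzyloxy)-3-iodo-2-(methoxymethoxy)phenyl]-3-[4-(benzyloxy)phenyl]propan-1-one | COCOc1c(I)c(OCc2ccccc2)cc(OCc2ccccc2)c1C(=O)CCc1ccc(OCc2ccccc2)cc1 | intermediate
9 | 7-(benzyloxy)-2-[4-(benzyloxy)phenyl]-3-lithio-4H-chromen-4-one | [Li]c1c(-c2ccc(OCc3ccccc3)cc2)oc2cc(OCc3ccccc3)ccc2c1=O | intermediate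
10 | {7-(benzyloxy)-2-[4-(benzyloxy)phenyl]-4-oxo-4H-chromen-3-yl}zinc chloride | Cl[Zn]c1c(-c2ccc(OCc3ccccc3)cc2)oc2cc(OCc3ccccc3)ccc2c1=O | intermediate
11 | 7-(benzyloxy)-2-[4-(benzyloxy)phenyl]-3-{4,6-bis(benzyloxy)-3-[3-(4-(benzyloxy)phenyl)propanoyl]-2-(methoxymethoxy)phenyl}-4H-chromen-4-one | COCOc1c(-c2c(-c3ccc(OCc4ccccc4)cc3)oc3cc(OCc4ccccc4)ccc3c2=O)c(OCc2ccccc2)cc(OCc2ccccc2)c1C(=O)CCc1ccc(OCc2ccccc2)cc1 | intermediate
12 | 7-(benzyloxy)-2-[4-(benzyloxy)phenyl]-3-{4,6-bis(benzyloxy)-3-[3-(4-(benzyloxy)phenyl)propanoyl]-2-hydroxyphenyl}-4H-chromen-4-one | O=C(CCc1ccc(OCc2ccccc2)cc1)c1c(OCc2ccccc2)cc(OCc2ccccc2)c(-c2c(-c3ccc(OCc4ccccc4)cc3)oc3cc(OCc4ccccc4)ccc3c2=O)c1O | intermediate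
13 | ketal enolate from addition of O2' to C2 of 12 (C2 bound to both ring oxygens, C3=C4–O−; anion, racemic at the ketal carbon) | [O-]C1=C2c3c(OCc4ccccc4)cc(OCc4ccccc4)c(C(=O)CCc4ccc(OCc5ccccc5)cc4)c3OC2(c2ccc(OCc3ccccc3)cc2)Oc2cc(OCc3ccccc3)ccc12 | intermediate
14 | 1-{4,6-bis(benzyloxy)-3-[4-(benzyloxy)-2-hydroxybenzoyl]-2-[4-(benzyloxy)phenyl]-1-benzofuran-7-yl}-3-[4-(benzyloxy)phenyl]propan-1-one | O=C(CCc1ccc(OCc2ccccc2)cc1)c1c(OCc2ccccc2)cc(OCc2ccccc2)c2c(C(=O)c3ccc(OCc4ccccc4)cc3O)c(-c3ccc(OCc4ccccc4)cc3)oc12 | intermediate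
15 | 1-[3-(2,4-dihydroxybenzoyl)-4,6-dihydroxy-2-(4-hydroxyphenyl)-1-benzofuran-7-yl]-3-(4-hydroxyphenyl)propan-1-one | O=C(CCc1ccc(O)cc1)c1c(O)cc(O)c2c(C(=O)c3ccc(O)cc3O)c(-c3ccc(O)cc3)oc12 | target

**Step count and risks**

Total step count: 9. Longest linear sequence: 7 steps (phloretin 5 to 15, steps 3–9).

Steps most likely to fail:

Step 8 (proposed new method). The phenoxide is stabilised by conjugation with the neighbouring ketone and may fail to add to the electron-rich C2 in the 5-endo mode, or the adduct may revert faster than the pyranone opens, so that no ring-switch takes place. The fallback uses known chemistry and sets out from 8. Sonogashira coupling with 1-(benzyloxy)-4-ethynylbenzene (PdCl2(PPh3)2, CuI, Et3N, THF, 50 °C) should give the MOM-protected diarylalkyne F1. Dilute HCl in MeOH/THF should then give the o-alkynylphenol F2. Palladium-catalysed carbonylative annulation of F2 with 2,4-bis(benzyloxy)-1-iodobenzene (Pd(PPh3)4, K2CO3, CO 1 atm, MeCN, 50 °C) proceeds by 5-endo-dig oxypalladation of the alkyne by the aroylpalladium species and reductive elimination. It should give the hexabenzyl 3-aroyl-2-arylbenzofuran F3, which has the full skeleton. Hydrogenolysis under the conditions of step 9 returns to the route at 15.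

Step 6. Transmetalation and reductive elimination at a junction with four ortho substituents may be slow, so that protonation of the zinc reagent and reduction of the aryl iodide win. The fallback reverses the roles of the partners and sets out from 4 and 8. Lithiation of 4 as in step 6 and quenching with I2 at −78 °C should give the 3-iodoflavone F4. Miyaura borylation of 8 (B2pin2, XPhos Pd G2, KOAc, dioxane, 90 °C) should give the aryl pinacolboronate F5. Suzuki–Miyaura coupling of F4 with F5 (SPhos Pd G3, K3PO4, toluene/water, 80 °C) returns to the route at 11.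

Step 3. Discrimination between the chelated hydroxyl and the other three may be incomplete, so that under- and over-benzylation give a mixture. The fallback sets out from 5. Exhaustive benzylation (BnBr in excess, K2CO3, DMF, 70 °C) should give tetra-O-benzylphloretin F6, in which the two ether groups ortho to the ketone are equivalent. MgBr2·OEt2 (toluene/Et2O, reflux) then cleaves one benzyl ether ortho to the carbonyl by chelation and returns to the route at 6.

Further compounds
F1 | step 8 | 1-[4,6-bis(benzyloxy)-3-{[4-(benzyloxy)phenyl]ethynyl}-2-(methoxymethoxy)phenyl]-3-[4-(benzyloxy)phenyl]propan-1-one | COCOc1c(C#Cc2ccc(OCc3ccccc3)cc2)c(OCc2ccccc2)cc(OCc2ccccc2)c1C(=O)CCc1ccc(OCc2ccccc2)cc1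
F2 | step 8 | 1-[4,6-bis(benzyloxy)-3-{[4-(benzyloxy)phenyl]ethynyl}-2-hydroxyphenyl]-3-[4-(benzyloxy)phenyl]propan-1-one | O=C(CCc1ccc(OCc2ccccc2)cc1)c1c(OCc2ccccc2)cc(OCc2ccccc2)c(C#Cc2ccc(OCc3ccccc3)cc2)c1O
F3 | step 8 | 1-{4,6-bis(benzyloxy)-3-[2,4-bis(benzyloxy)benzoyl]-2-[4-(benzyloxy)phenyl]-1-benzofuran-7-yl}-3-[4-(benzyloxy)phenyl]propan-1-one | O=C(CCc1ccc(OCc2ccccc2)cc1)c1c(OCc2ccccc2)cc(OCc2ccccc2)c2c(C(=O)c3ccc(OCc4ccccc4)cc3OCc3ccccc3)c(-c3ccc(OCc4ccccc4)cc3)oc12
F4 | step 6 | 7-(benzyloxy)-2-[4-(benzyloxy)phenyl]-3-iodo-4H-chromen-4-one | O=c1c(I)c(-c2ccc(OCc3ccccc3)cc2)oc2cc(OCc3ccccc3)ccc12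
F5 | step 6 | 1-[4,6-bis(benzyloxy)-2-(methoxymethoxy)-3-(4,4,5,5-tetramethyl-1,3,2-dioxaborolan-2-yl)phenyl]-3-[4-(benzyloxy)phenyl]propan-1-one | COCOc1c(B2OC(C)(C)C(C)(C)O2)c(OCc2ccccc2)cc(OCc2ccccc2)c1C(=O)CCc1ccc(OCc2ccccc2)cc1
F6 | step 3 | 1-[2,4,6-tris(benzyloxy)phenyl]-3-[4-(benzyloxy)phenyl]propan-1-one | O=C(CCc1ccc(OCc2ccccc2)cc1)c1c(OCc2ccccc2)cc(OCc2ccccc2)cc1OCc1ccccc1
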